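## The problem

The target (31) is a sesquiterpenoid diol diangelate built around one cyclobutane that is bridged twice. In the numbering used throughout, C1 is the quaternary carbon bearing CH3 and CH2O‑angeloyl. C2 (CH) and C8 (C–CH3) are the cyclobutane carbons joined by the four‑carbon bridge C1–C11–C10–C9 (C11 = CH–O‑angeloyl). C3 and C7 are the cyclobutane CH carbons joined on the opposite face by the enone bridge C4(=O)–C5H=C6(CH3), so a bicyclo[4.1.1]octane and a bicyclo[3.1.1]heptenone share the four‑membered ring. Four of the six stereocentres (C2, C3, C7, C8) are locked to one another by the double bridging, which leaves three things to control: the absolute sense of the cage, the CH3/CH2O arrangement at C1, and the carbinol C11. C11 can be set from C1, because a free C1–CH2OH can deliver hydride to a C11 ketone. C1, however, relates to the orientation of the unsymmetrical enone bridge only across the cyclobutane, with no group in reach to relay it; this remote relation is the hard stereochemical problem. Two quaternary carbons (C1, C8) must be made on or next to the strained ring, and C8 must end as a bare methyl group. The angelates isomerise to tiglates under basic, nucleophilic or forcing conditions and survive neither hydrides nor organometallic reagents; cations next to the cyclobutane invite Wagner–Meerwein shifts; the C11 hydroxyl is neopentyl and hindered. The feature that opens the key step is that C2 and C8 are a CH and a carbon bearing a one‑carbon group. They map onto the two bridgeheads of a 1‑acylbicyclo[1.1.0]butane, whose central bond, opened from outside, puts the new bridge anti to both exo wing substituents, as the two bridges of the target require.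

## Retrosynthesis

**Esters last (31 ⇒ 28 + 29).** The two C–O ester bonds are cut first. Angelates tolerate none of the hydride, cuprate or base steps needed earlier, so diol 28 is acylated with angelic acid 29 in the final step. The forward reaction must acylate the hindered C11 hydroxyl without Z to E isomerisation.

**Enone bridge (28 ⇒ 27 ⇒ 25 ⇒ 24).** The C6–CH3 bond and the C5=C6 bond are cut, leading to keto aldehyde 24 with an acetyl group on C3 and a formyl group on C7. A diketone with two acetyl groups would close in both orientations; the acetyl/formyl pair fixes the ketone on C3 (aldol condensation to 25), and the methyl group is then added to C6 by cuprate addition and dehydrogenation (27). Keto aldehyde 24 could equally be closed and methylated in the other orientation (methyllithium addition and oxidative allylic transposition), and every chiral reagent of the route exists in both antipodes. The plan therefore needs an appreciable facial preference in the annulation below, but does not stand or fall with its predicted sense.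

**Functional‑group level (24 ⇒ 22 ⇒ 19 ⇒ 17).** No skeletal bond is cut here. The two carbonyl groups come from silyl‑protected carbinols (23, 22). The C8 methyl group comes from the ester that activates the key step (19 → 20 → 21 → 22). The C11 carbinol comes from the ketone of 17 by reduction directed by the free C1–CH2OH (18), and the resulting 1,3‑diol is carried as acetonide 19. The forward steps must leave the two wing silyl ethers untouched until both are removed together.

**Seven‑membered ring (17 ⇒ 11 + 15).** Bonds C1–C2 and C8–C9 are cut. Cutting C1–C11 or C10–C11 instead would leave a cis‑1,3‑disubstituted cyclobutane, with two quaternary carbons, still to be made. This cut removes the ring and both quaternary carbons at once, and turns the cyclobutane stereochemistry into the exo,exo geometry of bicyclobutane 11. The partner is the achiral dienol ether 15. The forward reaction must attack the hydrogen‑bearing bridgehead, close (4+3) rather than (3+2), and choose one face of the enol ether carbon. For the last point the two wing substituents are made unequal in size: a branched 1‑silyloxyethyl group on C3 and a CH2OTBS group on C7.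

**Bicyclobutane (11 ⇒ 10 ⇒ 8 ⇒ 6 ⇒ 5 ⇒ 4 ⇒ 2 + 3).** Bonds C8–C2 and C8–C7 are cut (intramolecular carbene addition of diazo ester 10). The E‑alkene geometry becomes the exo position of CH2OTBS. The stereocentre next to the carbene carbon comes from a Johnson–Claisen rearrangement (6 + 7 → 8), with chirality transferred from the carbinol of 6. That carbinol is set by asymmetric transfer hydrogenation of ynone 4, which is assembled from alkyne 2 and Weinreb amide 3. Every precursor is acyclic, and only one stereocentre (that of 5) has to be created by a reagent.

**Dienol ether (15 ⇒ 14 ⇒ 13 ⇒ 12).** The vinyl–carbonyl bond is cut. Hydroxy ester 12 gives Weinreb amide 13, then vinyl ketone 14, which is silylated on oxygen twice. The stereocentre of 12 is erased on enolisation, so 15 carries no stereochemical information.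

## Roads not taken

Alternative 1: The cut is C1–C11, made last on a substrate that already contains the cyclobutane and the enone bridge. SmI2 would turn an α‑bromo ester at C1 into a samarium enolate that adds to an aldehyde at the end of the chain on C8, giving hydroxy ester A1. The merits are real. The samarium Reformatsky reaction is among the best closures for seven‑membered rings. It makes the quaternary C1 and the carbinol C11 in one step through a chelated transition state. The C1 ester is one reduction from CH2OH, whereas the chosen plan spends three steps turning its C8 ester into a methyl group. The weak points are these. The enone is itself reducible by SmI2. The planar samarium enolate sees the enone bridge only across the cyclobutane, so the remote C1 problem is not solved any better. Above all, the step presupposes a bicyclo[3.1.1]heptenone carrying two different functionalised arms on its one‑carbon bridges, and nothing in the strategy makes that cyclobutane. In ring‑closure precedent this road is ahead of the chosen one. Against that the chosen plan sets convergence (two short arms), the cyclobutane stereochemistry from bicyclobutane geometry, and two bonds and two quaternary carbons from one step.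

Alternative 2: The cut is the cyclobutane bond C3–C8. A nitrile‑stabilised carbanion at C8 in the seven‑membered ring of a cis‑fused bicycle would open a C3–C4 epoxide in the six‑membered ring (4‑exo), giving cyano alcohol A2 with oxygen already on C4. Epoxynitrile cyclisation is a classical, dependable cyclobutane synthesis, and the precursor is an ordinary fused 6–7 system open to annulation logic and conformational control. Its key step is chemically more conservative than the chosen one. The weak points are the transannular geometry (the carbanion must reach C3 anti to the C–O bond through a boat‑like ring, forming both bridged bicycles at once against strain) and a precursor with six stereocentres, including the quaternary C1 in a flexible ring, which means a long linear sequence. The nitrile must still become a methyl group and the saturated C5–C6 bond must still be dehydrogenated, so nothing is saved against the chosen route after the key step. The chosen plan builds the strain early, where it drives the reaction, instead of paying for it at the end. Its price is a key step without direct precedent.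

Alternative 3: The cut is C5–C6, at the end. The silyl enol ether of an acetyl group on C3 would add 6‑exo‑dig to an ethynyl group on C7 under a cationic monovalent gold catalyst such as Ph3PAuNTf2, giving exo‑methylene ketone A3, which is isomerised to the enone. As an end game this is at least as good as the chosen one. The regiochemistry is fixed by which carbon carries which group, the methyl carbon is already in place, and no face‑sensitive dehydrogenation is needed. But it is only an end game. It presupposes the whole bicyclo[4.1.1]octane with both quaternary carbons, which is the actual problem. A terminal alkyne would also compete in the carbene step that makes the bicyclobutane, so it would have to be made late from the aldehyde, costing the step it saves. The chosen plan sets against it that its aldehyde and methyl ketone come directly from two silyl ethers that pass unchanged through the carbene and Lewis‑acid steps.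

Key step: step 11

Remark: Weinreb amide 3 is treated as a catalogue compound. Ring compounds are described with the locants C1–C11 defined under "The problem"; "anti" for a C3 or C7 substituent means on the cyclobutane face opposite the bridge C1–C11–C10–C9.

Step 1
Reactants: 1 (S)-but-3-yn-2-ol
Product: 2 (S)-tert-butyl(but-3-yn-2-yloxy)dimethylsilane
Conditions: TBSCl, imidazole, CH2Cl2, 0 °C to rt
Reagents that add atoms: tert-butyldimethylsilyl chloride, CC(C)(C)[Si](C)(C)Cl
Why: Routine silylation of a secondary alcohol; the stereocentre is a spectator that makes the later C3 wing branched and is oxidised away in step 18.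

Step 2
Reactants: 2 (S)-tert-butyl(but-3-yn-2-yloxy)dimethylsilane; 3 2-[(tert-butyldimethylsilyl)oxy]-N-methoxy-N-methylacetamide
Product: 4 (5S)-1,5-bis[(tert-butyldimethylsilyl)oxy]hex-3-yn-2-one
Conditions: n-BuLi, THF, −78 °C; then 3, −78 to 0 °C; aq. NH4Cl
Reagents that add atoms: none
Why: Weinreb ketone synthesis: the chelated tetrahedral intermediate of the lithium acetylide and the amide survives until work-up, so addition stops at the ynone.

Step 3
Reactants: 4 (5S)-1,5-bis[(tert-butyldimethylsilyl)oxy]hex-3-yn-2-one
Product: 5 (2R,5S)-1,5-bis[(tert-butyldimethylsilyl)oxy]hex-3-yn-2-ol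
Conditions: RuCl(p-cymene)[(S,S)-TsDPEN] (1 mol %), iPrOH, rt
Reagents that add atoms: none
Why: Noyori asymmetric transfer hydrogenation of an alkynyl ketone; the alkyne is the π-substituent recognised by the catalyst, so the (S,S)-ligand is expected to give the (2R)-carbinol under catalyst control, independent of the remote silyloxy centre.

Step 4
Reactants: 5 (2R,5S)-1,5-bis[(tert-butyldimethylsilyl)oxy]hex-3-yn-2-ol
Product: 6 (2R,3E,5S)-1,5-bis[(tert-butyldimethylsilyl)oxy]hex-3-en-2-ol
Conditions: NaAlH2(OCH2CH2OMe)2, THF, 0 °C to rt; aq. potassium sodium tartrate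
Reagents that add atoms: none
Why: Hydroxyl-directed trans-hydroalumination of the propargylic alcohol gives only the E-alkene; the temperature is kept low so that the γ-silyloxy group is not eliminated to an allene.

Step 5
Reactants: 6 (2R,3E,5S)-1,5-bis[(tert-butyldimethylsilyl)oxy]hex-3-en-2-ol; 7 trimethyl orthoacetate
Product: 8 methyl (3S,4E)-6-[(tert-butyldimethylsilyl)oxy]-3-[(1S)-1-[(tert-butyldimethylsilyl)oxy]ethyl]hex-4-enoate
Conditions: EtCO2H (cat.), xylene, 135 °C, MeOH distilled off
Reagents that add atoms: none
Why: Johnson–Claisen rearrangement through a chair transition state with CH2OTBS equatorial; this gives the E-alkene and transfers the carbinol configuration of 6 completely to the new (3S) centre.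

Step 6
Reactants: 8 methyl (3S,4E)-6-[(tert-butyldimethylsilyl)oxy]-3-[(1S)-1-[(tert-butyldimethylsilyl)oxy]ethyl]hex-4-enoate
Product: 10 methyl (3R,4E)-6-[(tert-butyldimethylsilyl)oxy]-3-[(1S)-1-[(tert-butyldimethylsilyl)oxy]ethyl]-2-diazohex-4-enoate, via trifluoroacetyl ester 9 (not isolated)
Conditions: LiN(iPr)2, THF, −78 °C; CF3CO2CH2CF3; then 4-acetamidobenzenesulfonyl azide, Et3N, MeCN, rt
Reagents that add atoms: 4-acetamidobenzenesulfonyl azide, CC(=O)Nc1ccc(cc1)S(=O)(=O)N=[N+]=[N-]; 2,2,2-trifluoroethyl trifluoroacetate, O=C(OCC(F)(F)F)C(F)(F)F (its CF3CO group is carried by 9 only)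
Why: Detrifluoroacetylative diazo transfer: the ester enolate is C-acylated, and the activated 1,3-dicarbonyl compound takes N2 from the sulfonyl azide with loss of the trifluoroacetyl group as the sulfonamide; the C3 centre is untouched (its descriptor changes only through priorities).

Step 7
Reactants: 10 methyl (3R,4E)-6-[(tert-butyldimethylsilyl)oxy]-3-[(1S)-1-[(tert-butyldimethylsilyl)oxy]ethyl]-2-diazohex-4-enoate
Product: 11 methyl (2R,4S)-2-exo-[(1S)-1-[(tert-butyldimethylsilyl)oxy]ethyl]-4-exo-{[(tert-butyldimethylsilyl)oxy]methyl}bicyclo[1.1.0]butane-1-carboxylate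
Conditions: Rh2(NTTL)4 (1 mol %; the enantiomer matched to 10), toluene, −78 °C, slow addition of 10
Reagents that add atoms: none
Why: Rhodium-carbene intramolecular cyclopropanation of a 2-diazopent-4-enoate to a bicyclobutane carboxylate; the E-alkene puts CH2OTBS exo, allylic strain in the folded transition state puts the silyloxyethyl group exo, and the absolute configuration follows from the (3R) centre of 10. The bulky carboxylate ligand at −78 °C is chosen to let cyclopropanation outrun the 1,2-hydride shift.

Step 8
Reactants: 12 methyl (S)-3-hydroxy-2-methylpropanoate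
Product: 13 (S)-3-hydroxy-N-methoxy-N,2-dimethylpropanamide
Conditions: MeNHOMe·HCl, iPrMgCl, THF, −20 °C
Reagents that add atoms: N,O-dimethylhydroxylamine hydrochloride, CNOC.Cl
Why: Aminolysis of the ester by the magnesium amide of N,O-dimethylhydroxylamine (Weinreb amide formation), which tolerates the free hydroxyl as its magnesium alkoxide.

Step 9
Reactants: 13 (S)-3-hydroxy-N-methoxy-N,2-dimethylpropanamide
Product: 14 (S)-1-hydroxy-2-methylpent-4-en-3-one
Conditions: CH2=CHMgBr (2.5 equiv), THF, 0 °C; inverse quench into cold 1 M HCl
Reagents that add atoms: vinylmagnesium bromide, C=C[Mg]Br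
Why: Weinreb ketone synthesis; the cold acidic inverse quench protonates the released amine before it can add to the enone, and the crude ketone is used at once to forestall oxa-Michael ring closure.

Step 10
Reactants: 14 (S)-1-hydroxy-2-methylpent-4-en-3-one
Product: 15 (2Z)-2-methyl-1,3-bis[(trimethylsilyl)oxy]penta-2,4-diene
Conditions: Me3SiOTf (2.3 equiv), Et3N, Et2O, −78 to 0 °C
Reagents that add atoms: trimethylsilyl trifluoromethanesulfonate, C[Si](C)(C)OS(=O)(=O)C(F)(F)F
Why: O-silylation of the hydroxyl and soft enolisation of the ketone at its only enolisable carbon; the larger CH2OSiMe3 group is expected to lie cis to OSiMe3 (Z), away from the vinyl group, and the stereocentre of 14 is erased.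

Step 11
Reactants: 11 exo,exo-bicyclobutane methyl ester; 15 (2Z)-bis-silyl dienol ether
Product: 17 β-hydroxy ketone (bicyclo[4.1.1]octane with C8–CO2Me and C11=O; C1 bears CH3 on the C3 side and CH2OH on the C7 side; C3-anti-[(1S)-1-(TBSO)ethyl]; C7-anti-CH2OTBS), via bis-silyl annulation adduct 16 (not isolated)
Conditions: Me3SiNTf2 (10 mol %), 2,6-di-tert-butyl-4-methylpyridine (5 mol %), CH2Cl2, −78 to −40 °C; then citric acid, MeOH/H2O, 0 °C
Reagents that add atoms: none
Why: Proposed new method: the silyl Lewis acid silylates the ester carbonyl of 11, and the tetrasubstituted enol-ether carbon of 15 attacks the hydrogen-bearing bridgehead C2 from outside along the axis of the central bond; this cleaves the bond and leaves a cyclobutyl silyl ketene acetal at C8 and an O-silylated vinyl ketone, and the ketene acetal carbon then adds to the vinyl terminus C9 (intramolecular Mukaiyama–Michael addition) while the silyl group passes to the next ester. The closest known reaction type is the Lewis-acid-catalysed formal (4+3) annulation of 3-aryl acylbicyclobutanes with silyl dienol ethers, together with silylium-catalysed Mukaiyama–Michael additions to enoates. The seven-membered ring closes in the 7-endo-trig mode. C2 and C8 are set by the mechanism, since backside opening of the central bond puts both new bonds on the face opposite the two exo wing substituents. C1 is set by which face of the enol-ether carbon bonds to C2, and the flat C(OSiMe3)(vinyl) unit is expected to avoid the branched silyloxyethyl wing on C3 and sit over the smaller CH2OTBS wing on C7, which leaves CH2O on the C7 side after ring closure. The step needs (4+3) rather than (3+2) closure: aldol closure onto C11 would join two fully substituted carbons next to the quaternary C1, whereas C9 is an unhindered CH2, and release of the bicyclobutane strain (about 65 kcal/mol) pays for both quaternary carbons. The mild acid in the work-up removes both trimethylsilyl groups and leaves the TBS ethers.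

Step 12
Reactants: 17 β-hydroxy ketone
Product: 18 anti-diol (C11–OH cis to the C1 methyl and trans to C1–CH2OH)
Conditions: Me4NBH(OAc)3, MeCN/AcOH (1:1), −30 to 0 °C
Reagents that add atoms: none
Why: Hydroxyl-directed triacetoxyborohydride reduction (Evans–Saksena reduction): the C1–CH2O–boron species delivers hydride to the face of C11 on which the CH2O arm lies, so the new hydroxyl is trans to CH2OH; the ester and silyl ethers are inert to this reagent.

Step 13
Reactants: 18 anti-diol
Product: 19 acetonide (2,2-dimethyl-1,3-dioxane across C11–O and C1–CH2–O)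
Conditions: Me2C(OMe)2, PPTS (cat.), CH2Cl2, rt
Reagents that add atoms: 2,2-dimethoxypropane, COC(C)(C)OC
Why: Acid-catalysed transacetalisation of the 1,3-diol to a trans-fused six-membered acetonide; one group protects both hydroxyls against every step up to 21.

Step 14
Reactants: 19 acetonide ester
Product: 20 C8-hydroxymethyl compound
Conditions: LiAlH4, THF, 0 °C to reflux
Reagents that add atoms: none
Why: Hydride reduction of the hindered quaternary ester to the primary alcohol; acetonide and silyl ethers are stable.

Step 15
Reactants: 20 C8-hydroxymethyl compound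
Product: 21 C8-CH2 mesylate
Conditions: MsCl, Et3N, CH2Cl2, 0 °C
Reagents that add atoms: methanesulfonyl chloride, CS(=O)(=O)Cl
Why: Sulfonylation through the sulfene, which is little affected by the neopentyl environment.

Step 16
Reactants: 21 C8-CH2 mesylate
Product: 22 C8-methyl compound
Conditions: LiBHEt3, THF, 65 °C
Reagents that add atoms: none
Why: SN2 displacement of a neopentyl sulfonate by triethylborohydride, the standard reagent for this hindered class; no cation forms, so the cyclobutane cannot rearrange.

Step 17
Reactants: 22 C8-methyl bis-TBS ether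
Product: 23 diol (C3–CH(OH)CH3 and C7–CH2OH)
Conditions: Bu4NF, THF, rt to 50 °C
Reagents that add atoms: none
Why: Fluoride cleavage of both silyl ethers in one operation; the acetonide is untouched.

Step 18
Reactants: 23 diol
Product: 24 keto aldehyde (C3–COCH3 and C7–CHO, both anti)
Conditions: Dess–Martin periodinane, NaHCO3, CH2Cl2, rt
Reagents that add atoms: none
Why: Dess–Martin oxidation of the secondary and the primary alcohol under buffered, non-epimerising conditions; the spectator stereocentre from 1 disappears here.

Step 19
Reactants: 24 keto aldehyde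
Product: 25 tricyclic enone (C4=O, C5=C6 with H on C6; acetonide)
Conditions: piperidine, AcOH, toluene, 80 °C
Reagents that add atoms: none
Why: Intramolecular aldol condensation, 6-(enolendo)-exo-trig: the enamine or enol of the methyl ketone attacks the formyl carbon held close on the same cyclobutane face, and E1cB dehydration makes the closure irreversible, so any reversible epimerisation at C3 or C7 is funnelled to the product.

Step 20
Reactants: 25 tricyclic enone
Product: 27 β-methyl enone (C5=C6–CH3; acetonide), via trimethylsilyl enol ether 26 (not isolated)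
Conditions: MeLi, CuI, Et2O, 0 °C; then 25, Me3SiCl, THF, −78 °C; then Pd(OAc)2, MeCN, rt
Reagents that add atoms: methyllithium, [Li]C; chlorotrimethylsilane, C[Si](C)(C)Cl (its silyl group is carried by 26 only)
Why: Silyl-accelerated conjugate addition of Me2CuLi to C6 from the face away from the C8 methyl group, then Saegusa–Ito dehydrogenation of the regiodefined silyl enol ether; C6–H is the only β-hydrogen, so the double bond can only return to C5=C6 and the transient C6 stereocentre is erased.

Step 21
Reactants: 27 β-methyl enone acetonide
Product: 28 enone diol (C1–CH2OH and C11–OH)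
Conditions: 80% aq. AcOH, 40 °C
Reagents that add atoms: none
Why: Mild hydrolysis of the acetonide; the enone and the cage carry no group that ionises under these conditions.

Step 22
Reactants: 28 enone diol; 29 angelic acid
Product: 31 CNP0240716.1, via angelic 2,4,6-trichlorobenzoic anhydride 30 (not isolated)
Conditions: 29 (6 equiv), 2,4,6-trichlorobenzoyl chloride, Et3N, toluene, rt; then 28, 80 °C
Reagents that add atoms: 2,4,6-trichlorobenzoyl chloride, O=C(Cl)c1c(Cl)cc(Cl)cc1Cl (its atoms are carried by 30 only)
Why: Yamaguchi esterification without a nucleophilic catalyst, the established way to make angelates of hindered alcohols, because no species is present that adds reversibly to the Z-enoate and isomerises it; both hydroxyls are acylated, the primary one first.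

Compound list

1 | (S)-but-3-yn-2-ol | C[C@H](O)C#C | starting material
2 | (S)-tert-butyl(but-3-yn-2-yloxy)dimethylsilane | C[C@H](O[Si](C)(C)C(C)(C)C)C#C | intermediate
3 | 2-[(tert-butyldimethylsilyl)oxy]-N-methoxy-N-methylacetamide | CON(C)C(=O)CO[Si](C)(C)C(C)(C)C | starting material
4 | (5S)-1,5-bis[(tert-butyldimethylsilyl)oxy]hex-3-yn-2-one | C[C@H](O[Si](C)(C)C(C)(C)C)C#CC(=O)CO[Si](C)(C)C(C)(C)C | intermediate
5 | (2R,5S)-1,5-bis[(tert-butyldimethylsilyl)oxy]hex-3-yn-2-ol | C[C@H](O[Si](C)(C)C(C)(C)C)C#C[C@@H](O)CO[Si](C)(C)C(C)(C)C | intermediate
6 | (2R,3E,5S)-1,5-bis[(tert-butyldimethylsilyl)oxy]hex-3-en-2-ol | C[C@H](O[Si](C)(C)C(C)(C)C)/C=C/[C@@H](O)CO[Si](C)(C)C(C)(C)C | intermediate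
7 | trimethyl orthoacetate | COC(C)(OC)OC | starting material
8 | methyl (3S,4E)-6-[(tert-butyldimethylsilyl)oxy]-3-[(1S)-1-[(tert-butyldimethylsilyl)oxy]ethyl]hex-4-enoate | COC(=O)C[C@H]([C@H](C)O[Si](C)(C)C(C)(C)C)/C=C/CO[Si](C)(C)C(C)(C)C | intermediate
9 | methyl (3R,4E)-6-[(tert-butyldimethylsilyl)oxy]-3-[(1S)-1-[(tert-butyldimethylsilyl)oxy]ethyl]-2-(trifluoroacetyl)hex-4-enoate, C2 epimers | COC(=O)C(C(=O)C(F)(F)F)[C@H]([C@H](C)O[Si](C)(C)C(C)(C)C)/C=C/CO[Si](C)(C)C(C)(C)C | intermediate (not isolated)
10 | methyl (3R,4E)-6-[(tert-butyldimethylsilyl)oxy]-3-[(1S)-1-[(tert-butyldimethylsilyl)oxy]ethyl]-2-diazohex-4-enoate | COC(=O)C(=[N+]=[N-])[C@H]([C@H](C)O[Si](C)(C)C(C)(C)C)/C=C/CO[Si](C)(C)C(C)(C)C | intermediate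
11 | methyl (2R,4S)-2-exo-[(1S)-1-[(tert-butyldimethylsilyl)oxy]ethyl]-4-exo-{[(tert-butyldimethylsilyl)oxy]methyl}bicyclo[1.1.0]butane-1-carboxylate (ester bridgehead = C8, CH bridgehead = C2, silyloxyethyl wing = C3, silyloxymethyl wing = C7) | COC(=O)[C@]12[C@H]([C@H](C)O[Si](C)(C)C(C)(C)C)[C@H]1[C@@H]2CO[Si](C)(C)C(C)(C)C | intermediate
12 | methyl (S)-3-hydroxy-2-methylpropanoate | COC(=O)[C@@H](C)CO | starting material
13 | (S)-3-hydroxy-N-methoxy-N,2-dimethylpropanamide | CON(C)C(=O)[C@@H](C)CO | intermediate
14 | (S)-1-hydroxy-2-methylpent-4-en-3-one | C=CC(=O)[C@@H](C)CO | intermediate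
15 | (2Z)-2-methyl-1,3-bis[(trimethylsilyl)oxy]penta-2,4-diene | C=C/C(O[Si](C)(C)C)=C(\C)CO[Si](C)(C)C | intermediate
16 | bis-silyl annulation adduct: bicyclo[4.1.1]octene with C8–CO2Me, C10=C11–OSiMe3, C1(CH3)(CH2OSiMe3) with CH2O on the C7 side, C3-anti-[(1S)-1-(TBSO)ethyl], C7-anti-CH2OTBS | C[Si](C)(C)OC[C@@]1(C)[C@@H]2[C@@H]([C@H](C)O[Si](C)(C)C(C)(C)C)[C@@](C(=O)OC)([C@H]2CO[Si](C)(C)C(C)(C)C)CC=C1O[Si](C)(C)C | intermediate (not isolated)
17 | β-hydroxy ketone: as 16 with C11=O and free C1–CH2OH | OC[C@@]1(C)[C@@H]2[C@@H]([C@H](C)O[Si](C)(C)C(C)(C)C)[C@@](C(=O)OC)([C@H]2CO[Si](C)(C)C(C)(C)C)CCC1=O | intermediate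
18 | anti-diol: as 17 with C11–OH cis to the C1 methyl, trans to C1–CH2OH | OC[C@@]1(C)[C@@H]2[C@@H]([C@H](C)O[Si](C)(C)C(C)(C)C)[C@@](C(=O)OC)([C@H]2CO[Si](C)(C)C(C)(C)C)CC[C@@H]1O | intermediate
19 | acetonide of 18 (trans-fused 2,2-dimethyl-1,3-dioxane over O11 and C1–CH2O) | CC1(C)OC[C@@]2(C)[C@@H]3[C@@H]([C@H](C)O[Si](C)(C)C(C)(C)C)[C@@](C(=O)OC)([C@H]3CO[Si](C)(C)C(C)(C)C)CC[C@@H]2O1 | intermediate
20 | C8–CH2OH compound (otherwise as 19) | CC1(C)OC[C@@]2(C)[C@@H]3[C@@H]([C@H](C)O[Si](C)(C)C(C)(C)C)[C@@](CO)([C@H]3CO[Si](C)(C)C(C)(C)C)CC[C@@H]2O1 | intermediate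
21 | C8–CH2OMs compound | CC1(C)OC[C@@]2(C)[C@@H]3[C@@H]([C@H](C)O[Si](C)(C)C(C)(C)C)[C@@](COS(C)(=O)=O)([C@H]3CO[Si](C)(C)C(C)(C)C)CC[C@@H]2O1 | intermediate
22 | C8–CH3 compound | CC1(C)OC[C@@]2(C)[C@@H]3[C@@H]([C@H](C)O[Si](C)(C)C(C)(C)C)[C@@](C)([C@H]3CO[Si](C)(C)C(C)(C)C)CC[C@@H]2O1 | intermediate
23 | diol: C3-anti-[(1S)-1-hydroxyethyl], C7-anti-CH2OH | CC1(C)OC[C@@]2(C)[C@@H]3[C@@H]([C@H](C)O)[C@@](C)([C@H]3CO)CC[C@@H]2O1 | intermediate
24 | keto aldehyde: C3-anti-acetyl, C7-anti-formyl | CC1(C)OC[C@@]2(C)[C@@H]3[C@@H](C(C)=O)[C@@](C)([C@H]3C=O)CC[C@@H]2O1 | intermediate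
25 | tricyclic enone, C4=O, C5=C6(H), acetonide | CC1(C)OC[C@@]2(C)[C@@H]3[C@H]4C(=O)C=C[C@@H]3[C@@]4(C)CC[C@@H]2O1 | intermediate
26 | trimethylsilyl enol ether C4(OSiMe3)=C5, C6–CH3 on the face away from the C8 methyl | CC1(C)OC[C@@]2(C)[C@@H]3[C@H]4C(O[Si](C)(C)C)=C[C@@H](C)[C@@H]3[C@@]4(C)CC[C@@H]2O1 | intermediate (not isolated)
27 | β-methyl enone, C4=O, C5=C6(CH3), acetonide | CC1(C)OC[C@@]2(C)[C@@H]3[C@H]4C(=O)C=C(C)[C@@H]3[C@@]4(C)CC[C@@H]2O1 | intermediate
28 | enone diol (C1–CH2OH, C11–OH) | OC[C@@]1(C)[C@@H]2[C@H]3C(=O)C=C(C)[C@@H]2[C@@]3(C)CC[C@@H]1O | intermediate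
29 | angelic acid, (Z)-2-methylbut-2-enoic acid | C/C=C(/C)C(=O)O | starting material
30 | angelic 2,4,6-trichlorobenzoic anhydride | C/C=C(/C)C(=O)OC(=O)c1c(Cl)cc(Cl)cc1Cl | intermediate (not isolated)
31 | CNP0240716.1, the bis-angelate of 28 | C/C=C(/C)C(=O)OC[C@@]1(C)[C@@H]2[C@H]3C(=O)C=C(C)[C@@H]2[C@@]3(C)CC[C@@H]1OC(=O)/C(C)=C\C | target

Total step count: 22 (steps 1–7 bicyclobutane arm, 8–10 dienol ether arm, 11–22 after convergence). Longest linear sequence: 19 steps (1–7, then 11–22).

Least certain steps

Step 11 (proposed new method). Two things may go wrong. First, bond formation between a tetrasubstituted enol-ether carbon and a bridgehead that carries only hydrogen may be slower than acid-induced isomerisation of the bicyclobutane or protodesilylation of the diene. Second, the facial selectivity at C1 may be poor, because the two wings differ only at a distance from the reacting centre. Within the step, the bias can be raised by a larger silyl group on the C3 carbinol (TIPS or TBDPS from step 1), and the sense of the bias is not critical (see the enone-bridge paragraph above). The fallback uses known reactions only; it sets out from 11 and returns at 17. Copper-catalysed homoconjugate addition of isopropenylmagnesium bromide (CuBr·SMe2, PBu3, THF, −78 °C), with trapping of the ester enolate by but-3-en-1-yl triflate from the face away from the wings, gives the cis-1,3-dialkenyl cyclobutane F1. Ring-closing metathesis with the second-generation Grubbs catalyst closes the seven-membered ring as the C1=C11 cycloalkene F2. Hydroboration–oxidation places oxygen on the less substituted C11 (alcohol F3), and Dess–Martin oxidation gives the C1-methyl ketone F4. The more substituted trimethylsilyl enol ether F5 (Me3SiCl, NaI, Et3N, MeCN) is hydroxymethylated at C1 with aqueous formaldehyde and Sc(OTf)3 to give 17. The C1 epimers would have to be separated if this Mukaiyama aldol step is unselective.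

Step 7. The rhodium carbene has a tertiary allylic C–H next to it, so a 1,2-hydride shift may outrun cyclopropanation; the enantiomer of the catalyst must also be chosen to match the substrate stereocentre, since a mismatch may erode exo selectivity. The fallback avoids the carbene; it sets out from 8 and returns at 11. Epoxidation of 8 with mCPBA gives, after separation from its diastereomer, the trans-epoxide F6 with oxygen on the face opposite to that which C8 must bond to. KN(SiMe3)2 closes the cyclopropane by 3-exo opening of the epoxide with inversion at C2 (cyclopropyl carbinol F7). Mesylation gives the mesylate F8, and a second deprotonation α to the ester (KN(SiMe3)2, THF) displaces the mesylate with inversion at C7 to give 11.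

Step 16. Hydride displacement at the neopentyl carbon, flanked by two cis substituents, may be slow; attack at sulfur may then return 20, or a neighbouring silyl ether may participate. The fallback sets out from 20 and returns at 22. Dess–Martin oxidation gives the C8 aldehyde F9; p-toluenesulfonylhydrazide gives the tosylhydrazone F10; reduction with catecholborane and decomposition with NaOAc·3H2O gives the methyl group of 22 without any substitution at carbon.

Step 20. The cuprate should add from the face away from the C8 methyl group, which leaves the C6–H on the hindered face; the syn β-hydride elimination from palladium may therefore stall at the saturated ketone. The fallback uses an anti elimination; it sets out from the silyl enol ether 26, isolated after aqueous work-up, and returns at 27. N-Bromosuccinimide (THF, −78 °C) brominates C5 from the open face to give the bromo ketone F11, in which Br and C6–H are anti. Dehydrobromination with Li2CO3 and LiBr in DMF at 120 °C gives 27.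

Step 22. Acylation of the neopentyl C11 hydroxyl may be incomplete, and forcing it may cause Z to E isomerisation to the tiglate. The fallback builds the Z-alkene after acylation; it sets out from 28 and returns at 31. Esterification with 2-[bis(2,2,2-trifluoroethoxy)phosphoryl]propanoic acid (DCC, DMAP) gives the bis(phosphonopropionate) F12. Still–Gennari olefination with acetaldehyde (KN(SiMe3)2, 18-crown-6, THF, −78 °C) forms both (Z)-2-methylbut-2-enoates.

Further compounds

F1 | step 11 | cyclobutane with C2-isopropenyl and C8-(but-3-enyl)(CO2Me), both new groups syn to each other and anti to the wing substituents of 11 | C=C(C)[C@@H]1[C@@H]([C@H](C)O[Si](C)(C)C(C)(C)C)[C@](C(=O)OC)(CCC=C)[C@H]1CO[Si](C)(C)C(C)(C)C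
F2 | step 11 | bicyclo[4.1.1]octene ester with C1(CH3)=C11 | CC1=CCC[C@@]2(C(=O)OC)[C@H]([C@H](C)O[Si](C)(C)C(C)(C)C)[C@@H]1[C@@H]2CO[Si](C)(C)C(C)(C)C
F3 | step 11 | C11 alcohol with C1(H)CH3, epimers at C1 and C11 | CC1C(O)CC[C@@]2(C(=O)OC)[C@H]([C@H](C)O[Si](C)(C)C(C)(C)C)[C@@H]1[C@@H]2CO[Si](C)(C)C(C)(C)C
F4 | step 11 | C11 ketone with C1(H)CH3, C1 epimers | CC1C(=O)CC[C@@]2(C(=O)OC)[C@H]([C@H](C)O[Si](C)(C)C(C)(C)C)[C@@H]1[C@@H]2CO[Si](C)(C)C(C)(C)C
F5 | step 11 | trimethylsilyl enol ether C1(CH3)=C11(OSiMe3) | CC1=C(O[Si](C)(C)C)CC[C@@]2(C(=O)OC)[C@H]([C@H](C)O[Si](C)(C)C(C)(C)C)[C@@H]1[C@@H]2CO[Si](C)(C)C(C)(C)C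
F6 | step 7 | trans-4,5-epoxide of ester 8 (required diastereomer) | COC(=O)C[C@H]([C@H](C)O[Si](C)(C)C(C)(C)C)[C@H]1O[C@@H]1CO[Si](C)(C)C(C)(C)C
F7 | step 7 | cyclopropyl carbinol: methyl 2-(silyloxyethyl)-3-[1-hydroxy-2-(silyloxy)ethyl]cyclopropane-1-carboxylate, C1 of the ring unspecified | COC(=O)C1[C@H]([C@H](C)O[Si](C)(C)C(C)(C)C)[C@H]1[C@H](O)CO[Si](C)(C)C(C)(C)C
F8 | step 7 | mesylate of F7 | COC(=O)C1[C@H]([C@H](C)O[Si](C)(C)C(C)(C)C)[C@H]1[C@H](OS(C)(=O)=O)CO[Si](C)(C)C(C)(C)C
F9 | step 16 | C8 aldehyde corresponding to 20 | CC1(C)OC[C@@]2(C)[C@@H]3[C@@H]([C@H](C)O[Si](C)(C)C(C)(C)C)[C@@](C=O)([C@H]3CO[Si](C)(C)C(C)(C)C)CC[C@@H]2O1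
F10 | step 16 | (E)-p-toluenesulfonylhydrazone of F9 | CC1(C)OC[C@@]2(C)[C@@H]3[C@@H]([C@H](C)O[Si](C)(C)C(C)(C)C)[C@@](/C=N/NS(=O)(=O)c4ccc(C)cc4)([C@H]3CO[Si](C)(C)C(C)(C)C)CC[C@@H]2O1
F11 | step 20 | C5-bromo C6-methyl ketone, Br and C6–H anti | CC1(C)OC[C@@]2(C)[C@@H]3[C@H]4C(=O)[C@@H](Br)[C@@H](C)[C@@H]3[C@@]4(C)CC[C@@H]2O1
F12 | step 22 | bis{2-[bis(2,2,2-trifluoroethoxy)phosphoryl]propanoate} of diol 28, phosphonate α-carbons unspecified | CC(C(=O)OC[C@@]1(C)[C@@H]2[C@H]3C(=O)C=C(C)[C@@H]2[C@@]3(C)CC[C@@H]1OC(=O)C(C)P(=O)(OCC(F)(F)F)OCC(F)(F)F)P(=O)(OCC(F)(F)F)OCC(F)(F)F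
A1 | alternative 1 | tricyclic hydroxy ester from samarium Reformatsky closure of the C1–C11 bond | COC(=O)[C@@]1(C)[C@@H]2[C@H]3C(=O)C=C(C)[C@@H]2[C@@]3(C)CC[C@@H]1O
A2 | alternative 2 | tricyclic cyano alcohol from transannular epoxynitrile closure of the C3–C8 bond | CC(C)(C)[Si](C)(C)OC[C@@]1(C)[C@@H]2[C@H]3[C@@H](O)C[C@@H](C)[C@@H]2[C@@]3(C#N)CC[C@@H]1O[Si](C)(C)C(C)(C)C
A3 | alternative 3 | tricyclic exo-methylene ketone from Conia-ene closure of the C5–C6 bond | CC(C)(C)[Si](C)(C)OC[C@@]1(C)[C@@H]2[C@H]3C(=O)CC(=C)[C@@H]2[C@@]3(C)CC[C@@H]1O[Si](C)(C)C(C)(C)C
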